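## Analysis of the target

Compound 24 is a methylene-bridged pair of acylphloroglucinol-derived rings. Ring A is the gem-dimethyl, enolised β,β′-triketone of 2-propanoylfilicinic acid (22), ring B is a hexasubstituted benzene, and ring C is a 2,2-dimethyl-2H-pyran fused to ring B across C4a–C8a (O1–C2–C3=C4). Ring B carries oxygen on C5, C7 and C8a and carbon on C4a, C6 and C8: the pyran carbon C4 on C4a, the bridging CH2 on C6 and an acetyl group on C8. There is no stereocentre; the only stereochemical element is the C3=C4 alkene, which ring C holds cis, and ring A exists as rapidly equilibrating enol tautomers. Sensitive groups are the electron-rich chromene alkene (acid-induced hydration and dimerisation), the ortho-hydroxybenzyl bridge (it can reopen to an ortho-quinone methide under acid, base or heat) and the air-sensitive polyphenol and triketone. The difficulty lies in ring B: three oxygens and three different carbon substituents must be placed without error, and elaboration of a preformed acylphloroglucinol gives regioisomeric pyran fusion and a statistical methylene coupling. The strategy rests on the strict alternation of oxygen- and carbon-bearing carbons around ring B. This is the pattern of a head-to-tail union of three oxygen-substituted alkynes, C8a≡C8, C4a≡C5 and C6≡C7, the first two linked by the O1–C2–C3–C4 atoms of ring C. One structural limit shapes the route: while O1 is still an ynol ether oxygen, C3=C4 cannot be present, because an allyl alkynyl ether rearranges by a [3,3] shift far below room temperature. C3–C4 is therefore carried saturated with a methoxy group on C4, and the alkene is unveiled once ring B exists.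

## Retrosynthetic reasoning

24 ⇒ 20 + 22. The only bond joining the two halves is that between the bridging CH2 and the enolic carbon of ring A. Cutting it gives the benzylic methyl ether 20 and the acylfilicinic acid 22. In the forward direction 20 loses its methoxy group to form ortho-quinone methide 23, and the soft carbon nucleophile of 22 adds to it. With the electrophile fixed on C6 of ring B the union is a directed cross-coupling, not a three-component methylene coupling, and the most fragile bond of 24 is made last. 22 is traced to the acylphloroglucinol 21 by twofold C-methylation at one ring carbon.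

20 ⇒ 19 ⇒ 18. The two silyl groups are removed only just before the coupling, because free phenols flanking the benzylic ether are what trigger formation of 23. The C3=C4 alkene of 19 is traced to the C4 methoxy group of chromane 18 by 1,2-elimination. The alkene is not carried further back for a structural reason. In the diyne that precedes ring B, O1 is an ynol ether oxygen on C2; with C3=C4 in place this would be an allyl alkynyl ether, which cannot be isolated. A C4 ether cannot rearrange in this way, and it is expelled easily later because the C4 cation is benzylic and flanked by the ring oxygens. Only C3 carries a hydrogen that can be lost, so the alkene can form in one place only.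

18 ⇒ 16 ⇒ 15. The C8–acetyl bond is cut next. C8 is the only unsubstituted carbon of ring B in 15 and is ortho or para to all three oxygens, so electrophilic bromination can go nowhere else. Bromine–lithium exchange to 17 and acylation then deliver the ketone under basic conditions that leave both benzylic ethers intact. A Lewis-acid acylation or a Fries shift would ionise those ethers and is avoided.

15 ⇒ 11 + 14. This is the key disconnection. The three bonds C4a–C8a, C5–C6 and C7–C8 are cut, so that ring B falls apart into three alkynes and ring C opens with it. Cutting here is suggested by the 1,3,5-oxygen pattern, and no other set of cuts removes both rings at once while leaving every substituent of ring B already attached to an alkyne carbon. In the forward direction the metal must couple the two tethered alkynes of 11 first and then take up 14 in one orientation. Diyne 11 carries O1 bonded to C2, the gem-dimethyl group, the C4 methoxy group and the C5 silyloxy group; 14 carries the C7 silyloxy group and the C6 methoxymethyl group.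

14 ⇒ 12, and 11 ⇒ 9 ⇒ 7 + 8, 7 ⇒ 5. Both silyloxyalkynes are traced to terminal alkynes by oxygenation of the acetylide, through ynolates 13 and 6, and O-silylation. The ethynyl ether of 11 comes from the tertiary alcohol of 7 and the two carbons of 8, through dichlorovinyl ether 9 and lithium alkynyl ether 10. The silyloxyalkyne is made first because the ethynyl ether has an acidic C–H that could not be told apart from the other terminal alkyne. The tertiary hydroxyl is never silylated, so no selective desilylation beside a silyl ynol ether is needed.

5 ⇒ 4 ⇒ 2 + 3 ⇒ 1. The C4 methoxy group is placed by selective etherification of the secondary propargylic hydroxyl of diol 4. Diol 4 is cut at the C4–C4a bond into aldehyde 2 and the alkynyl Grignard reagent 3, and 2 comes from oxidative cleavage of the terminal alkene of 1.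

## Alternatives that were turned down

Alternative 1: The disconnection is the C7–C8 bond of ring B, with ring A and the bridging CH2 already attached to an open tetraketide chain masked as a 4-pyrone. In the forward key step Mg(OMe)2 opens the pyrone to the triketo ester, and the carbon between the acetyl group and its neighbouring ketone attacks the ester carbonyl. This gives A1, 2-[(3-acetyl-2,4,6-trihydroxyphenyl)methyl]-3,5-dihydroxy-4,4-dimethyl-6-propanoylcyclohexa-2,5-dien-1-one. In its favour, the closure is biomimetic and mild, it sets the acetyl group and all three ring B oxygens in one event, and the bridge is in place from the start, so no late fragment coupling is needed. On precedent for the key step it is stronger than the chosen route. Against it, A1 still lacks ring C. Its one free aromatic C–H lies between two hydroxyls, and the pyran must be fused through the hydroxyl next to the acetyl-bearing carbon. That hydroxyl is chelated and less nucleophilic, so the isomer fused through the other hydroxyl should compete or dominate. The annulation would also meet the enolised triketone of ring A, and the open chain has competing aldol closures. The chosen strategy bonds O1 to C8a and to the C2 quaternary carbon before ring B exists, so this regiochemical question cannot arise. It gives up precedent and offers complete positional control with ring C formed in the same step.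

Alternative 2: The disconnection is C3=C4 of ring C. In the forward key step the second-generation Grubbs catalyst joins a propenyl group on C4a to a 1,1-dimethylallyl ether on C8a with release of a small volatile alkene. This gives A2, 1-(5,7-dimethoxy-2,2-dimethyl-2H-chromen-8-yl)ethan-1-one. In its favour, the ring closure is mild and among the most dependable known, it delivers the alkene directly, and A2 already has the acetyl group on C8. On certainty of the key step it is clearly stronger. Against it, the step closes only ring C on a finished benzene ring, so the whole regiochemical problem of ring B is left to classical phloroglucinol chemistry. That chemistry must put a tertiary allyl ether on the chelated hydroxyl next to the acetyl group and a propenyl group beside it, and such aryl ethers are prone to Claisen shift and ionisation. The methyl ethers of A2 need strong Lewis acids for cleavage, which the chromene alkene does not tolerate. C6 is still unfunctionalised, so the bridge would come from a statistical methylene coupling. The chosen strategy forms two rings and three bonds in its key step, arrives with the C6 carbon in place and uses silyl groups that fluoride removes. It pays for this with an unproven key step.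

Alternative 3: The disconnection is C6–C7 and C4a–C5 of ring B. In the forward key step an alkoxycyclobutenone is heated with siloxyalkyne 14. Ring opening gives a vinylketene, which adds the alkyne and recloses by 4π opening and 6π closure to A3, 5-ethoxy-2-(methoxymethyl)-3-(triisopropylsilyloxy)phenol. In its favour, this benzannulation is established and metal-free, its regiochemistry follows from the same alkyne polarisation, it shares 14 with the chosen route, and the three oxygens emerge differentiated. On precedent it is stronger. Against it, A3 contains ring B only. The carbons that must become C4a and C8 carry hydrogen, and the oxygen that must become O1 carries an ethyl group. That ether must be cleaved beside a benzylic methyl ether and a silyl ether, then the pyran fused and the acetyl group introduced, each with a choice between two similar ring positions. The chosen strategy delivers rings B and C together, with O1 already bonded to C2 and exactly one open ring position.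

Key step: step 8

Assumption: the future C4 is a stereocentre in 4–7, 9–11 and 15–18. These compounds are made and used as racemates, drawn without configuration, because the centre is removed in step 11 and 24 is achiral. Compounds 1, 3 (as a THF solution), 8, 12 and 21 are taken as catalogue chemicals.

## Route

Step 1
Reactants: 1 2-methylpent-4-en-2-ol
Product: 2 3-hydroxy-3-methylbutanal
Conditions: O3, CH2Cl2, −78 °C; PPh3, −78 °C to rt
Reagents that add atoms: ozone, [O-][O+]=O
Why: Ozonolysis with reductive work-up cleaves the only alkene to the aldehyde under neutral conditions, which avoids acid- or base-induced dehydration of the β-hydroxy aldehyde; 2 should be used without prolonged storage.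

Step 2
Reactants: 2 3-hydroxy-3-methylbutanal; 3 ethynylmagnesium bromide
Product: 4 5-methylhex-1-yne-3,5-diol (racemic)
Conditions: HC≡CMgBr (2.5 equiv), THF, −78 to 0 °C; aq. NH4Cl
Reagents that add atoms: none
Why: Grignard 1,2-addition to the aldehyde after the first equivalent has deprotonated the tertiary hydroxyl; the new carbinol centre (future C4) forms without control, which is harmless because it is erased in step 11.

Step 3
Reactants: 4 5-methylhex-1-yne-3,5-diol
Product: 5 4-methoxy-2-methylhex-5-yn-2-ol (racemic)
Conditions: NaH (1.0 equiv), THF, 0 °C; MeI (1.05 equiv), 0 °C to rt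
Reagents that add atoms: iodomethane, CI
Why: Williamson etherification; with one equivalent of base the alkoxide sits on the more acidic and less hindered secondary propargylic oxygen, which is methylated in preference to the tertiary one, and the alkyne C–H is not touched at this basicity.

Step 4
Reactants: 5 4-methoxy-2-methylhex-5-yn-2-ol
Product: 7 4-methoxy-2-methyl-6-(triisopropylsilyloxy)hex-5-yn-2-ol (racemic), via dilithium ynolate alkoxide 6 (not isolated)
Conditions: n-BuLi (2.05 equiv), THF, −78 °C; LiOOt-Bu (from t-BuOOH, LiN(SiMe3)2), −78 to 0 °C; i-Pr3SiOTf (1.05 equiv), −78 °C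
Reagents that add atoms: tert-butyl hydroperoxide, CC(C)(C)OO; triisopropylsilyl trifluoromethanesulfonate, CC(C)[Si](C(C)C)(C(C)C)OS(=O)(=O)C(F)(F)F
Why: Electrophilic oxygenation of the lithium acetylide by the peroxide oxygen gives ynolate 6, and the bulky silyl triflate silylates an ynolate on oxygen; the hindered tertiary lithium alkoxide should not compete at −78 °C and returns the free alcohol on work-up.

Step 5
Reactants: 7 4-methoxy-2-methyl-6-(triisopropylsilyloxy)hex-5-yn-2-ol; 8 trichloroethylene
Product: 9 5-[(E)-1,2-dichloroethenyl]oxy-3-methoxy-5-methyl-1-(triisopropylsilyloxy)hex-1-yne (racemic)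
Conditions: KH (1.2 equiv), THF, 0 °C; Cl2C=CHCl (1.1 equiv), −50 °C to rt
Reagents that add atoms: none
Why: First stage of the dichlorovinyl ether route to ynol ethers: the potassium alkoxide generates dichloroacetylene from 8 and adds to it anti to give the E ether; tertiary alkoxides are competent, and no silyl group sits on a neighbouring oxygen that could migrate.

Step 6
Reactants: 9 5-[(E)-1,2-dichloroethenyl]oxy-3-methoxy-5-methyl-1-(triisopropylsilyloxy)hex-1-yne
Product: 11 5-(ethynyloxy)-3-methoxy-5-methyl-1-(triisopropylsilyloxy)hex-1-yne (racemic), via lithium alkynyl ether 10 (not isolated)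
Conditions: n-BuLi (2.2 equiv), Et2O, −78 °C; MeOH, −78 °C; cold work-up, used at once
Reagents that add atoms: none
Why: Second stage of the same ynol ether synthesis: dehydrochlorination and chlorine–lithium exchange give 10, which is protonated cold; the hindered silyl ynol ether should survive brief exposure to n-BuLi at −78 °C, and 11 is kept below 0 °C because tertiary ethynyl ethers fragment by a retro-ene path on warming.

Step 7
Reactants: 12 3-methoxyprop-1-yne
Product: 14 3-methoxy-1-(triisopropylsilyloxy)prop-1-yne, via lithium ynolate 13 (not isolated)
Conditions: n-BuLi (1.0 equiv), THF, −78 °C; LiOOt-Bu (from t-BuOOH, LiN(SiMe3)2), −78 to 0 °C; i-Pr3SiOTf (1.05 equiv), −78 °C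
Reagents that add atoms: tert-butyl hydroperoxide, CC(C)(C)OO; triisopropylsilyl trifluoromethanesulfonate, CC(C)[Si](C(C)C)(C(C)C)OS(=O)(=O)C(F)(F)F
Why: Same acetylide oxygenation and O-silylation as in step 4, here on a simple propargylic ether.

Step 8
Reactants: 11 5-(ethynyloxy)-3-methoxy-5-methyl-1-(triisopropylsilyloxy)hex-1-yne; 14 3-methoxy-1-(triisopropylsilyloxy)prop-1-yne
Product: 15 4-methoxy-6-(methoxymethyl)-2,2-dimethyl-5,7-bis(triisopropylsilyloxy)chromane (racemic)
Conditions: [Rh(cod)2]BF4 (5 mol %), rac-BINAP (5 mol %), H2 then Ar, CH2Cl2, rt; 14 (2 equiv), slow addition of 11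
Reagents that add atoms: none
Why: Proposed new method: the closest established reaction type is the cationic rhodium–bisphosphine [2+2+2] cyclotrimerisation of a tethered 1,7-diyne with a monoalkyne, in which a single ynol ether or ynamide partner is known, whereas here all three alkynes are oxygen-substituted and two are silyl ynol ethers. Monovalent rhodium is expected to bind both alkynes of 11 and undergo oxidative cyclisation to a trivalent rhodacyclopentadiene, which forms C4a–C8a and closes the six-membered ring C through the four-atom tether O1–C2–C3–C4, helped by the gem-dimethyl group on C2. Coordination and insertion of 14, then C–C reductive elimination, form C5–C6 and C7–C8, close the six-membered carbocycle ring B as an aromatic ring and return monovalent rhodium. No stereocentre is created; the C4 centre of 11 is carried through unchanged, so racemic BINAP suffices. The step needs cross- over homo-trimerisation, which the intramolecular first step and the slow addition of 11 to an excess of 14 should secure. It also needs one orientation of 14: union of its nucleophilic methoxymethyl-bearing carbon with the oxygen-bearing, carbene-like C5, and of its silyloxy carbon with the unhindered C8–H terminus, is the polarity-matched head-to-tail mode, and the opposite mode would place two triisopropylsilyloxy groups on adjacent carbons. A catalyst that turns over at room temperature is required because of the thermal lability of the tertiary ethynyl ether in 11.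

Step 9
Reactants: 15 4-methoxy-6-(methoxymethyl)-2,2-dimethyl-5,7-bis(triisopropylsilyloxy)chromane
Product: 16 8-bromo-4-methoxy-6-(methoxymethyl)-2,2-dimethyl-5,7-bis(triisopropylsilyloxy)chromane (racemic)
Conditions: NBS (1.05 equiv), MeCN/CH2Cl2, −20 to 0 °C, dark
Reagents that add atoms: N-bromosuccinimide, O=C1CCC(=O)N1Br
Why: Electrophilic aromatic bromination at C8, the only unsubstituted ring carbon and ortho or para to all three oxygens; no alkene is present at this stage and no strong acid is released.

Step 10
Reactants: 16 8-bromo-4-methoxy-6-(methoxymethyl)-2,2-dimethyl-5,7-bis(triisopropylsilyloxy)chromane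
Product: 18 1-[4-methoxy-6-(methoxymethyl)-2,2-dimethyl-5,7-bis(triisopropylsilyloxy)chroman-8-yl]ethan-1-one (racemic), via aryllithium 17 (not isolated)
Conditions: t-BuLi (2.1 equiv), Et2O, −78 °C; MeC(O)N(OMe)Me (3 equiv), −78 to −20 °C; aq. NH4Cl
Reagents that add atoms: N-methoxy-N-methylacetamide, CC(=O)N(C)OC
Why: Bromine–lithium exchange followed by Weinreb ketone synthesis; the chelated tetrahedral adduct prevents over-addition, and the basic conditions leave both benzylic methyl ethers and the silyl ethers intact.

Step 11
Reactants: 18 1-[4-methoxy-6-(methoxymethyl)-2,2-dimethyl-5,7-bis(triisopropylsilyloxy)chroman-8-yl]ethan-1-one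
Product: 19 1-[6-(methoxymethyl)-2,2-dimethyl-5,7-bis(triisopropylsilyloxy)-2H-chromen-8-yl]ethan-1-one
Conditions: CSA (10 mol %), 4 Å MS, toluene, 60 °C
Reagents that add atoms: none
Why: Acid-catalysed E1 loss of the C4 methoxy group, the standard way from 4-oxygenated chromanes to 2H-chromenes; the secondary C4 cation is stabilised by O1 and the silyloxy groups and should ionise well before the primary benzylic ether on C6, only C3 can lose a proton, and ring B has no free position to intercept the cation.

Step 12
Reactants: 19 1-[6-(methoxymethyl)-2,2-dimethyl-5,7-bis(triisopropylsilyloxy)-2H-chromen-8-yl]ethan-1-one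
Product: 20 1-[5,7-dihydroxy-6-(methoxymethyl)-2,2-dimethyl-2H-chromen-8-yl]ethan-1-one
Conditions: Bu4NF (2.2 equiv), AcOH (2.5 equiv), THF, 0 °C
Reagents that add atoms: none
Why: Fluoride cleavage of the two aryl silyl ethers; buffering with acetic acid keeps the phenols protonated so that methoxide is not expelled prematurely from the C6 benzylic position.

Step 13
Reactants: 21 1-(2,4,6-trihydroxyphenyl)propan-1-one
Product: 22 3,5-dihydroxy-4,4-dimethyl-2-propanoylcyclohexa-2,5-dien-1-one (propanoylfilicinic acid)
Conditions: NaOMe (3 equiv), MeI (2.2 equiv), MeOH, 0 °C to rt; aq. HCl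
Reagents that add atoms: iodomethane, CI
Why: Dearomatising geminal C-methylation of an acylphloroglucinol, the classical entry to acylfilicinic acids; over- and under-methylated by-products are removed by crystallisation or chromatography.

Step 14
Reactants: 20 1-[5,7-dihydroxy-6-(methoxymethyl)-2,2-dimethyl-2H-chromen-8-yl]ethan-1-one; 22 3,5-dihydroxy-4,4-dimethyl-2-propanoylcyclohexa-2,5-dien-1-one
Product: 24 2-[(8-acetyl-5,7-dihydroxy-2,2-dimethyl-2H-chromen-6-yl)methyl]-3,5-dihydroxy-4,4-dimethyl-6-propanoylcyclohexa-2,5-dien-1-one (CNP0153527.0), via ortho-quinone methide 23 (not isolated)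
Conditions: 22 (1.5 equiv), NaOAc (0.2 equiv), 1,4-dioxane, 80 °C
Reagents that add atoms: none
Why: Phenoxide-assisted 1,4-elimination of methoxide from 20 gives ortho-quinone methide 23, and Michael addition of the enolate carbon of 22 between its two carbonyl-type carbons restores the aromatic ring; every ring position of 20 is substituted, so self-condensation through ring carbon is excluded.

## Compound list

1 | 2-methylpent-4-en-2-ol | C=CCC(C)(C)O | starting material
2 | 3-hydroxy-3-methylbutanal | CC(C)(O)CC=O | intermediate
3 | ethynylmagnesium bromide | C#C[Mg]Br | starting material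
4 | 5-methylhex-1-yne-3,5-diol (racemic) | C#CC(O)CC(C)(C)O | intermediate
5 | 4-methoxy-2-methylhex-5-yn-2-ol (racemic) | C#CC(OC)CC(C)(C)O | intermediate
6 | dilithium 3-methoxy-5-methyl-5-oxidohex-1-yn-1-olate (racemic) | [Li+].[Li+].[O-]C#CC(OC)CC(C)(C)[O-] | intermediate
7 | 4-methoxy-2-methyl-6-(triisopropylsilyloxy)hex-5-yn-2-ol (racemic) | CC(C)(O)CC(OC)C#CO[Si](C(C)C)(C(C)C)C(C)C | intermediate
8 | trichloroethylene | ClC=C(Cl)Cl | starting material
9 | 5-[(E)-1,2-dichloroethenyl]oxy-3-methoxy-5-methyl-1-(triisopropylsilyloxy)hex-1-yne (racemic) | Cl/C=C(/Cl)OC(C)(C)CC(OC)C#CO[Si](C(C)C)(C(C)C)C(C)C | intermediate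
10 | 5-(lithioethynyloxy)-3-methoxy-5-methyl-1-(triisopropylsilyloxy)hex-1-yne (racemic) | [Li]C#COC(C)(C)CC(OC)C#CO[Si](C(C)C)(C(C)C)C(C)C | intermediate
11 | 5-(ethynyloxy)-3-methoxy-5-methyl-1-(triisopropylsilyloxy)hex-1-yne (racemic) | C#COC(C)(C)CC(OC)C#CO[Si](C(C)C)(C(C)C)C(C)C | intermediate
12 | 3-methoxyprop-1-yne | COCC#C | starting material
13 | lithium 3-methoxyprop-1-yn-1-olate | [Li+].[O-]C#CCOC | intermediate
14 | 3-methoxy-1-(triisopropylsilyloxy)prop-1-yne | COCC#CO[Si](C(C)C)(C(C)C)C(C)C | intermediate
15 | 4-methoxy-6-(methoxymethyl)-2,2-dimethyl-5,7-bis(triisopropylsilyloxy)chromane (racemic) | COCc1c(O[Si](C(C)C)(C(C)C)C(C)C)cc2OC(C)(C)CC(OC)c2c1O[Si](C(C)C)(C(C)C)C(C)C | intermediate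
16 | 8-bromo-4-methoxy-6-(methoxymethyl)-2,2-dimethyl-5,7-bis(triisopropylsilyloxy)chromane (racemic) | COCc1c(O[Si](C(C)C)(C(C)C)C(C)C)c(Br)c2OC(C)(C)CC(OC)c2c1O[Si](C(C)C)(C(C)C)C(C)C | intermediate
17 | 8-lithio-4-methoxy-6-(methoxymethyl)-2,2-dimethyl-5,7-bis(triisopropylsilyloxy)chromane (racemic) | COCc1c(O[Si](C(C)C)(C(C)C)C(C)C)c([Li])c2OC(C)(C)CC(OC)c2c1O[Si](C(C)C)(C(C)C)C(C)C | intermediate
18 | 1-[4-methoxy-6-(methoxymethyl)-2,2-dimethyl-5,7-bis(triisopropylsilyloxy)chroman-8-yl]ethan-1-one (racemic) | COCc1c(O[Si](C(C)C)(C(C)C)C(C)C)c(C(C)=O)c2OC(C)(C)CC(OC)c2c1O[Si](C(C)C)(C(C)C)C(C)C | intermediate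
19 | 1-[6-(methoxymethyl)-2,2-dimethyl-5,7-bis(triisopropylsilyloxy)-2H-chromen-8-yl]ethan-1-one | COCc1c(O[Si](C(C)C)(C(C)C)C(C)C)c(C(C)=O)c2OC(C)(C)C=Cc2c1O[Si](C(C)C)(C(C)C)C(C)C | intermediate
20 | 1-[5,7-dihydroxy-6-(methoxymethyl)-2,2-dimethyl-2H-chromen-8-yl]ethan-1-one | COCc1c(O)c(C(C)=O)c2OC(C)(C)C=Cc2c1O | intermediate
21 | 1-(2,4,6-trihydroxyphenyl)propan-1-one | CCC(=O)c1c(O)cc(O)cc1O | starting material
22 | 3,5-dihydroxy-4,4-dimethyl-2-propanoylcyclohexa-2,5-dien-1-one | CCC(=O)C1=C(O)C(C)(C)C(O)=CC1=O | intermediate
23 | 8-acetyl-7-hydroxy-2,2-dimethyl-6-methylidene-2H-chromen-5(6H)-one | C=C1C(=O)C2=C(OC(C)(C)C=C2)C(C(C)=O)=C1O | intermediate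
24 | 2-[(8-acetyl-5,7-dihydroxy-2,2-dimethyl-2H-chromen-6-yl)methyl]-3,5-dihydroxy-4,4-dimethyl-6-propanoylcyclohexa-2,5-dien-1-one | CCC(=O)C1=C(O)C(C)(C)C(O)=C(Cc2c(O)c3c(c(C(C)=O)c2O)OC(C)(C)C=C3)C1=O | target

## Step count and risks

Total step count: 14. Longest linear sequence: 12 steps (steps 1–6, 8–12 and 14; steps 7 and 13 are side branches).

Least certain steps:

Step 8 (key step, proposed new method). The most likely failure is consumption of the alkynes before oxidative cyclisation. The cationic rhodium complex can act as a Lewis acid on the silyl ynol ethers (ketene formation, oligomerisation), the tertiary ethynyl ether can fragment, and 14 can homotrimerise. All three partners are far more electron-rich and acid-labile than the alkynes for which this catalysis is established. Insertion of 14 in the inverted sense is the second possibility. The fallback uses known chemistry, sets out from 2 and returns at 24. Compound 2 is heated with commercial 2,4,6-trihydroxyacetophenone in pyridine, which brings about dehydration to the enal, condensation at a ring carbon and 6π-electrocyclisation. After separation from the 6-acetyl isomer this gives 1-(5,7-dihydroxy-2,2-dimethyl-2H-chromen-8-yl)ethan-1-one F1. Aminomethylation of its only free ring carbon, C6, with dimethylmethylideneammonium iodide (Mannich reaction) gives 1-[6-[(dimethylamino)methyl]-5,7-dihydroxy-2,2-dimethyl-2H-chromen-8-yl]ethan-1-one F2. Heating F2 with 22 in dioxane expels the amine to give 23 and then 24. This fallback gives up the positional control of the pyran fusion and accepts an isomer separation.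

Step 6. The most likely failure is loss of the terminal tertiary ynol ether during quench, work-up and concentration, by retro-ene fragmentation on warming and by acid-catalysed hydration on silica. Metalation next to the C4 methoxy group by excess n-BuLi is the second possibility. The fallback sets out from 9 and returns at 16. The lithium alkynyl ether 10 is quenched with Me3SiCl instead of a proton source, to give the C-silylated and more robust 3-methoxy-5-methyl-1-(triisopropylsilyloxy)-5-[(trimethylsilyl)ethynyloxy]hex-1-yne F3. Cyclotrimerisation of F3 with 14 under the conditions of step 8 gives 4-methoxy-6-(methoxymethyl)-2,2-dimethyl-8-(trimethylsilyl)-5,7-bis(triisopropylsilyloxy)chromane F4. Ipso-bromodesilylation of F4 with NBS gives 16. The price is a bulky group at the C8 terminus in the key step, so orientation of 14 would then rest on alkyne polarisation alone.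

Step 10. The most likely failure is slow addition of the doubly ortho-substituted aryllithium 17 to the amide. This allows migration of the neighbouring silyl group from oxygen to C8 on warming, or proton transfer from the amide that returns 15. The fallback sets out from 16 and returns at 18. Stille coupling of 16 with tributyl(1-ethoxyvinyl)stannane under Pd(PPh3)4 catalysis (zerovalent palladium) gives 8-(1-ethoxyethenyl)-4-methoxy-6-(methoxymethyl)-2,2-dimethyl-5,7-bis(triisopropylsilyloxy)chromane F5. Brief hydrolysis of the enol ether with dilute aqueous oxalic acid at 0 °C gives 18.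

Step 11. The most likely failure is competing ionisation of the primary benzylic ether on C6, followed by attack of that cation on the newly formed chromene alkene to give oligomers; acid-induced dimerisation of the chromene is a related loss. The fallback sets out from 18 and returns at 24, and it replaces acid ionisation by phenoxide-driven elimination. Desilylation of 18 with Bu4NF and AcOH gives 1-[5,7-dihydroxy-4-methoxy-6-(methoxymethyl)-2,2-dimethylchroman-8-yl]ethan-1-one F6. F6 is heated with 22 and NaOAc in dioxane. The C5 phenoxide expels the C4 methoxy group, and the resulting quinone methide tautomerises irreversibly to the chromene by loss of a C3 proton. The C6 quinone methide is captured by 22 as in step 14, and addition of 22 at C4 is expected to be reversible.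

Step 14. The most likely failure is slow expulsion of methoxide, so that 23 forms only at temperatures where it is intercepted by the chromene alkene of a second molecule or alkylates 22 on oxygen. The fallback sets out from 19 and returns at 24, and it forms the same bond by condensation and reduction. Oxidation of the benzylic methyl ether of 19 with DDQ in wet CH2Cl2 gives 8-acetyl-2,2-dimethyl-5,7-bis(triisopropylsilyloxy)-2H-chromene-6-carbaldehyde F7. Desilylation with Bu4NF and AcOH gives 8-acetyl-5,7-dihydroxy-2,2-dimethyl-2H-chromene-6-carbaldehyde F8. Knoevenagel condensation of F8 with 22 under proline catalysis, in the presence of diethyl 2,6-dimethyl-1,4-dihydropyridine-3,5-dicarboxylate as hydride donor, reduces the alkylidene intermediate as it forms and gives 24.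

## Further compounds

F1 | step 8 | 1-(5,7-dihydroxy-2,2-dimethyl-2H-chromen-8-yl)ethan-1-one | CC(=O)c1c(O)cc(O)c2C=CC(C)(C)Oc12
F2 | step 8 | 1-[6-[(dimethylamino)methyl]-5,7-dihydroxy-2,2-dimethyl-2H-chromen-8-yl]ethan-1-one | CC(=O)c1c(O)c(CN(C)C)c(O)c2C=CC(C)(C)Oc12
F3 | step 6 | 3-methoxy-5-methyl-1-(triisopropylsilyloxy)-5-[(trimethylsilyl)ethynyloxy]hex-1-yne (racemic) | C[Si](C)(C)C#COC(C)(C)CC(OC)C#CO[Si](C(C)C)(C(C)C)C(C)C
F4 | step 6 | 4-methoxy-6-(methoxymethyl)-2,2-dimethyl-8-(trimethylsilyl)-5,7-bis(triisopropylsilyloxy)chromane (racemic) | COCc1c(O[Si](C(C)C)(C(C)C)C(C)C)c([Si](C)(C)C)c2OC(C)(C)CC(OC)c2c1O[Si](C(C)C)(C(C)C)C(C)C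
F5 | step 10 | 8-(1-ethoxyethenyl)-4-methoxy-6-(methoxymethyl)-2,2-dimethyl-5,7-bis(triisopropylsilyloxy)chromane (racemic) | COCc1c(O[Si](C(C)C)(C(C)C)C(C)C)c(C(=C)OCC)c2OC(C)(C)CC(OC)c2c1O[Si](C(C)C)(C(C)C)C(C)C
F6 | step 11 | 1-[5,7-dihydroxy-4-methoxy-6-(methoxymethyl)-2,2-dimethylchroman-8-yl]ethan-1-one (racemic) | COCc1c(O)c(C(C)=O)c2OC(C)(C)CC(OC)c2c1O
F7 | step 14 | 8-acetyl-2,2-dimethyl-5,7-bis(triisopropylsilyloxy)-2H-chromene-6-carbaldehyde | O=Cc1c(O[Si](C(C)C)(C(C)C)C(C)C)c(C(C)=O)c2OC(C)(C)C=Cc2c1O[Si](C(C)C)(C(C)C)C(C)C
F8 | step 14 | 8-acetyl-5,7-dihydroxy-2,2-dimethyl-2H-chromene-6-carbaldehyde | O=Cc1c(O)c(C(C)=O)c2OC(C)(C)C=Cc2c1O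
A1 | alternative 1 | 2-[(3-acetyl-2,4,6-trihydroxyphenyl)methyl]-3,5-dihydroxy-4,4-dimethyl-6-propanoylcyclohexa-2,5-dien-1-one | CCC(=O)C1=C(O)C(C)(C)C(O)=C(Cc2c(O)cc(O)c(C(C)=O)c2O)C1=O
A2 | alternative 2 | 1-(5,7-dimethoxy-2,2-dimethyl-2H-chromen-8-yl)ethan-1-one | CC(=O)c1c(OC)cc(OC)c2C=CC(C)(C)Oc12
A3 | alternative 3 | 5-ethoxy-2-(methoxymethyl)-3-(triisopropylsilyloxy)phenol | COCc1c(O)cc(OCC)cc1O[Si](C(C)C)(C(C)C)C(C)C
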